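The 1,2-dioxane (O1–O2–C3–C4–C5–C6) is opened at O1–C6. The quaternary peroxide carbon C6 and the E-configured C7=C8 alkene, whose C8 carries an ethyl and a CH2 group too similar for any olefination to tell apart, are folded back into one tetrasubstituted allene C6=C7=C8 of M configuration. A gold-catalysed 6-exo addition of the C3 hydroperoxide to C6 should then form the ring, the C6 stereocentre and the alkene geometry in one operation by axis-to-centre transfer. The precursor 29 is the open-chain (3S,4R,6M,10R,11E) hydroperoxy allene with a free C1 hydroxyl, assembled from an ethynyl carbinol and an aldol-derived iodide.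

Key step: step 20

Remark: the allene of 28 and 29 is a stereogenic axis that a name must specify; the axis required is M (equivalently aR), the sense written in the SMILES of 28 and 29.
Remark: 29 and 30 carry a free C1 hydroxyl instead of a silyl ether, because oxetane perhydrolysis releases it free, O-silylation beside a hydroperoxide is unselective, an eight-membered closure cannot compete with the six-membered one, and a final deprotection is saved.
Remark: lithium and boron derivatives of a numbered compound (acetylides, alkoxides, the boron enolate of 17) are treated as that compound under the stated conditions; 17 and 18 are taken as commercial.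

Step 1
Reactants: 1 (E)-pent-2-enal; 2 ethylmagnesium bromide
Product: 3 rac-(E)-hept-4-en-3-ol
Conditions: EtMgBr, Et2O, −78 → 0 °C; aq. NH4Cl
Reagents that add atoms: none
Why: Grignard 1,2-addition to the enal should give the racemic secondary allylic alcohol, and no stereocontrol is sought because step 2 resolves it.

Step 2
Reactants: 3 rac-(E)-hept-4-en-3-ol
Product: 4 (3R,4E)-hept-4-en-3-ol
Conditions: Ti(OiPr)4, L-(+)-DIPT, t-BuOOH (0.6 equiv), 4 Å MS, CH2Cl2, −20 °C, stopped just past half conversion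
Reagents that add atoms: none
Why: Sharpless kinetic resolution, in which the L-(+)-tartrate complex should epoxidise the (S)-alcohol far faster and leave the (R)-alcohol in high enantiomeric purity.

Step 3
Reactants: 4 (3R,4E)-hept-4-en-3-ol; 5 triethyl orthoacetate
Product: 6 ethyl (3R,4E)-3-ethylhept-4-enoate
Conditions: MeC(OEt)3, EtCO2H (cat.), 140 °C, EtOH distilled off
Reagents that add atoms: none
Why: Johnson–Claisen rearrangement through a chair with the carbinol ethyl equatorial should transfer the carbinol configuration suprafacially to the new stereocentre (C10 of the target, R) and form the E alkene (C11=C12).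

Step 4
Reactants: 6 ethyl (3R,4E)-3-ethylhept-4-enoate; 7 dimethyl (1-diazo-2-oxopropyl)phosphonate
Product: 9 (4R,5E)-4-ethyloct-5-en-1-yne, via (3R,4E)-3-ethylhept-4-enal 8 (not isolated)
Conditions: i-Bu2AlH, CH2Cl2, −78 °C; MeOH; then K2CO3, 7, MeOH, 0 °C → rt
Reagents that add atoms: none
Why: the aluminium hemiacetal formed at −78 °C should release the aldehyde only on methanolysis, where Ohira–Bestmann (Seyferth–Gilbert) homologation gives the terminal alkyne, the stereocentre being β to the carbonyl and unable to epimerise.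

Step 5
Reactants: 9 (4R,5E)-4-ethyloct-5-en-1-yne; 10 ethyl chloroformate
Product: 11 ethyl (5R,6E)-5-ethylnon-6-en-2-ynoate
Conditions: n-BuLi, THF, −78 °C; ClCO2Et, −78 → 0 °C
Reagents that add atoms: none
Why: deprotonation of the terminal alkyne and C-acylation of the lithium acetylide by the chloroformate is a standard route to ynoates.

Step 6
Reactants: 11 ethyl (5R,6E)-5-ethylnon-6-en-2-ynoate; 2 ethylmagnesium bromide
Product: 12 ethyl (2Z,5R,6E)-3,5-diethylnona-2,6-dienoate
Conditions: EtMgBr (2.4 equiv), CuBr·SMe2 (1.2 equiv), THF, −40 °C; then 11, −78 °C; MeOH, −78 °C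
Reagents that add atoms: none
Why: syn carbocupration (conjugate addition) of the diethylcuprate to the ynoate and cold protonation of the alkenylcuprate with retention should place the new ethyl trans to the ester, which is the 2Z enoate.

Step 7
Reactants: 12 ethyl (2Z,5R,6E)-3,5-diethylnona-2,6-dienoate
Product: 13 (2Z,5R,6E)-3,5-diethylnona-2,6-dien-1-ol
Conditions: i-Bu2AlH (2.5 equiv), CH2Cl2, −78 → 0 °C; aq. potassium sodium tartrate
Reagents that add atoms: none
Why: 1,2-reduction of the enoate by the aluminium hydride gives the allylic alcohol without touching either alkene geometry.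

Step 8
Reactants: 13 (2Z,5R,6E)-3,5-diethylnona-2,6-dien-1-ol
Product: 14 {(2S,3R)-3-ethyl-3-[(2R,3E)-2-ethylhex-3-en-1-yl]oxiran-2-yl}methanol
Conditions: Ti(OiPr)4 (cat.), L-(+)-DET (cat.), t-BuOOH, 4 Å MS, CH2Cl2, −20 °C
Reagents that add atoms: tert-butyl hydroperoxide, CC(C)(C)OO
Why: Sharpless asymmetric epoxidation, in which the L-(+)-tartrate complex should deliver oxygen to the face that gives the (2S,3R) epoxide of this Z (nerol-type) allylic alcohol, setting the future C8–O centre while the isolated alkene, not being allylic to a hydroxyl, stays untouched.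

Step 9
Reactants: 14 {(2S,3R)-3-ethyl-3-[(2R,3E)-2-ethylhex-3-en-1-yl]oxiran-2-yl}methanol
Product: 15 (2R,3R)-2-(chloromethyl)-3-ethyl-3-[(2R,3E)-2-ethylhex-3-en-1-yl]oxirane
Conditions: PPh3, CCl4, NaHCO3, reflux
Reagents that add atoms: tetrachloromethane, ClC(Cl)(Cl)Cl
Why: Appel chlorination of the primary alcohol under bicarbonate buffering should leave the acid-sensitive trisubstituted epoxide intact.

Step 10
Reactants: 15 (2R,3R)-2-(chloromethyl)-3-ethyl-3-[(2R,3E)-2-ethylhex-3-en-1-yl]oxirane
Product: 16 (3R,5R,6E)-3,5-diethylnon-6-en-1-yn-3-ol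
Conditions: n-BuLi (3.5 equiv), THF, −78 → −30 °C; aq. NH4Cl
Reagents that add atoms: none
Why: base-induced fragmentation of the 2,3-epoxy chloride (deprotonation next to chlorine, epoxide opening to a chlorovinyl alkoxide, dehydrochlorination) gives the ethynyl carbinol without breaking the tertiary C–O bond, so the carbinol centre (C8) keeps its R configuration.

Step 11
Reactants: 17 (4S)-4-benzyl-3-butanoyl-1,3-oxazolidin-2-one; 18 3-{[tert-butyl(dimethyl)silyl]oxy}propanal
Product: 19 (4S)-4-benzyl-3-[(2S,3R)-5-{[tert-butyl(dimethyl)silyl]oxy}-2-ethyl-3-hydroxypentanoyl]-1,3-oxazolidin-2-one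
Conditions: Bu2BOTf, i-Pr2NEt, CH2Cl2, −78 → 0 °C; 18, −78 → 0 °C; pH 7 buffer, MeOH, H2O2
Reagents that add atoms: none
Why: Evans syn aldol, in which the Z boron enolate reacts through a Zimmerman–Traxler chair on the face away from the benzyl group and so sets C4 and the C3 carbinol (syn, 2S,3R in the acyl chain).

Step 12
Reactants: 19 (4S)-4-benzyl-3-[(2S,3R)-5-{[tert-butyl(dimethyl)silyl]oxy}-2-ethyl-3-hydroxypentanoyl]-1,3-oxazolidin-2-one
Product: 20 (4S)-4-benzyl-3-[(2S,3R)-3,5-bis{[tert-butyl(dimethyl)silyl]oxy}-2-ethylpentanoyl]-1,3-oxazolidin-2-one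
Conditions: TBSOTf, 2,6-lutidine, CH2Cl2, −78 → 0 °C
Reagents that add atoms: tert-butyldimethylsilyl trifluoromethanesulfonate, CC(C)(C)[Si](C)(C)OS(=O)(=O)C(F)(F)F
Why: silylation of the secondary alcohol with the silyl triflate and a hindered base protects C3–O and removes the risk of retro-aldol cleavage.

Step 13
Reactants: 20 (4S)-4-benzyl-3-[(2S,3R)-3,5-bis{[tert-butyl(dimethyl)silyl]oxy}-2-ethylpentanoyl]-1,3-oxazolidin-2-one
Product: 21 (2R,3R)-3,5-bis{[tert-butyl(dimethyl)silyl]oxy}-2-ethylpentan-1-ol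
Conditions: LiBH4, MeOH (1 equiv), THF, 0 °C
Reagents that add atoms: none
Why: reductive removal of the oxazolidinone with the borohydride gives the primary alcohol (C5) without epimerising the adjacent C4.

Step 14
Reactants: 21 (2R,3R)-3,5-bis{[tert-butyl(dimethyl)silyl]oxy}-2-ethylpentan-1-ol
Product: 22 (3R,4S)-1,3-bis{[tert-butyl(dimethyl)silyl]oxy}-4-(iodomethyl)hexane
Conditions: I2, PPh3, imidazole, CH2Cl2, 0 °C → rt
Reagents that add atoms: iodine, II
Why: Appel-type iodination of the primary alcohol proceeds under buffered conditions that both silyl ethers tolerate.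

Step 15
Reactants: 16 (3R,5R,6E)-3,5-diethylnon-6-en-1-yn-3-ol; 22 (3R,4S)-1,3-bis{[tert-butyl(dimethyl)silyl]oxy}-4-(iodomethyl)hexane
Product: 23 (3E,5R,7R,11R,12R)-12,14-bis{[tert-butyl(dimethyl)silyl]oxy}-5,7,11-triethyltetradec-3-en-8-yn-7-ol
Conditions: 16, n-BuLi (2.1 equiv), THF/DMPU, −78 → −20 °C; then 22, −20 °C → rt
Reagents that add atoms: none
Why: SN2 alkylation of the lithium acetylide (as the alkoxide–acetylide dianion) by the primary iodide in a dipolar cosolvent forms C5–C6, C-alkylation being much faster than O-alkylation of the hindered tertiary alkoxide.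

Step 16
Reactants: 23 (3E,5R,7R,11R,12R)-12,14-bis{[tert-butyl(dimethyl)silyl]oxy}-5,7,11-triethyltetradec-3-en-8-yn-7-ol
Product: 24 (3R,4R,8R,10R,11E)-4,8,10-triethyltetradec-11-en-6-yne-1,3,8-triol
Conditions: TBAF, THF, rt → 40 °C
Reagents that add atoms: none
Why: fluoride-mediated cleavage of both silyl ethers frees the 1,3-diol needed for the oxetane.

Step 17
Reactants: 24 (3R,4R,8R,10R,11E)-4,8,10-triethyltetradec-11-en-6-yne-1,3,8-triol
Product: 26 (3E,5R,7R,11R)-5,7-diethyl-11-[(2R)-oxetan-2-yl]tridec-3-en-8-yn-7-ol, via primary tosylate 25 (not isolated)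
Conditions: TsCl (1.05 equiv), Et3N, Me3N·HCl (cat.), CH2Cl2, 0 °C; then crude 25, KOtBu, THF, 0 °C → rt
Reagents that add atoms: none
Why: selective sulfonylation of the only primary hydroxyl followed by intramolecular Williamson etherification (4-exo-tet) by the C3 alkoxide closes the oxetane with retention at C3, since the C3–O bond is not broken.

Step 18
Reactants: 26 (3E,5R,7R,11R)-5,7-diethyl-11-[(2R)-oxetan-2-yl]tridec-3-en-8-yn-7-ol; 2 ethylmagnesium bromide
Product: 28 (2R)-2-[(3R,5M,9R,10E)-5,7,9-triethyltrideca-5,6,10-trien-3-yl]oxetane, via propargylic mesylate 27 (not isolated)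
Conditions: n-BuLi, THF, −78 °C; MsCl, −78 °C; then EtMgBr, CuBr·SMe2, LiBr, THF, −78 → −40 °C
Reagents that add atoms: none
Why: anti-SN2′ substitution of the tertiary propargylic mesylate by the ethylcopper reagent (centre-to-axis chirality transfer) should add ethyl to C6 anti to the departing C8–O bond and so convert the R carbinol into the M allene.

Step 19
Reactants: 28 (2R)-2-[(3R,5M,9R,10E)-5,7,9-triethyltrideca-5,6,10-trien-3-yl]oxetane
Product: 29 (3S,4R,6M,10R,11E)-4,6,8,10-tetraethyl-3-hydroperoxytetradeca-6,7,11-trien-1-ol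
Conditions: H2O2 (anhydrous, in Et2O), MoO2(acac)2 (cat.), Et2O, 0 °C → rt
Reagents that add atoms: hydrogen peroxide, OO
Why: molybdenum-catalysed perhydrolysis of the oxetane should open the ring at the more substituted carbon C3 with inversion, giving the 3S hydroperoxide (anti to the C4 ethyl) and freeing the C1 alcohol.

Step 20
Reactants: 29 (3S,4R,6M,10R,11E)-4,6,8,10-tetraethyl-3-hydroperoxytetradeca-6,7,11-trien-1-ol
Product: 30 2-[(3S,4R,6S)-6-[(1E,4R,5E)-2,4-diethylocta-1,5-dien-1-yl]-4,6-diethyl-1,2-dioxan-3-yl]ethan-1-ol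
Conditions: Ph3PAuNTf2 (5 mol%), 4 Å MS, CH2Cl2, −20 → 0 °C, dark
Reagents that add atoms: none
Why: Proposed new method: cationic monovalent gold should bind the C6=C7 π bond of the allene on the face that carries C9, the terminal hydroperoxide oxygen should add anti to C6 through a chair in which the C3 and C4 substituents and the C6 ethyl sit equatorial while the slender, still sp-hybridised C7 arm is axial, and protodeauration of the C7 alkenylgold with retention should release the catalyst. The closest known reaction type is the gold-catalysed exo-hydroalkoxylation of allenyl alcohols with axis-to-centre chirality transfer; a hydroperoxide is a weaker base but a better nucleophile than an alcohol, and monovalent gold is a poor one-electron reductant, so O–O cleavage is not expected at low temperature. The 1,2-dioxane ring (O1–O2–C3–C4–C5–C6) closes in a 6-exo mode at the allene terminus C6. The new stereocentre C6 (S) is controlled by the M axis acting through stereospecific anti addition together with the chair preference, and the same event places H cis to C9 and the C8 ethyl cis to C6, which is the 7E geometry. The step needs regioselectivity for C6 over C8 (six- against eight-membered ring), chemoselectivity for oxygen attack over carbocyclisation onto the C11=C12 alkene or attack by the C1 hydroxyl (a 6-exo heteroatom nucleophile against an unactivated alkene and an eight-membered closure), and ring closure faster than gold-induced axis epimerisation, which the fully substituted allene, the low temperature and the non-coordinating counterion should favour.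

Step 21
Reactants: 30 2-[(3S,4R,6S)-6-[(1E,4R,5E)-2,4-diethylocta-1,5-dien-1-yl]-4,6-diethyl-1,2-dioxan-3-yl]ethan-1-ol
Product: 32 2-[(3S,4R,6S)-6-[(1E,4R,5E)-2,4-diethylocta-1,5-dien-1-yl]-4,6-diethyl-1,2-dioxan-3-yl]acetic acid, via dioxanyl acetaldehyde 31 (not isolated)
Conditions: TEMPO (cat.), PhI(OAc)2, CH2Cl2, rt; then t-BuOH/H2O, 2-methylbut-2-ene, NaH2PO4, NaClO2, 0 °C → rt
Reagents that add atoms: sodium chlorite, [Na+].[O-]Cl=O
Why: nitroxyl-catalysed oxidation of the primary alcohol to the aldehyde and Pinnick oxidation to the acid are both compatible with a dialkyl peroxide, and the alkene scavenger protects the two alkenes from hypochlorous acid.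

Compound list
1 | (E)-pent-2-enal | CC/C=C/C=O | starting material
2 | ethylmagnesium bromide | CC[Mg]Br | starting material
3 | rac-(E)-hept-4-en-3-ol | CCC(O)/C=C/CC | intermediate
4 | (3R,4E)-hept-4-en-3-ol | CC[C@@H](O)/C=C/CC | intermediate
5 | triethyl orthoacetate | CC(OCC)(OCC)OCC | starting material
6 | ethyl (3R,4E)-3-ethylhept-4-enoate | CCOC(=O)C[C@@H](CC)/C=C/CC | intermediate
7 | dimethyl (1-diazo-2-oxopropyl)phosphonate | CC(=O)C(=[N+]=[N-])P(=O)(OC)OC | starting material
8 | (3R,4E)-3-ethylhept-4-enal | O=CC[C@@H](CC)/C=C/CC | intermediate (not isolated)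
9 | (4R,5E)-4-ethyloct-5-en-1-yne | C#CC[C@@H](CC)/C=C/CC | intermediate
10 | ethyl chloroformate | CCOC(=O)Cl | starting material
11 | ethyl (5R,6E)-5-ethylnon-6-en-2-ynoate | CCOC(=O)C#CC[C@@H](CC)/C=C/CC | intermediate
12 | ethyl (2Z,5R,6E)-3,5-diethylnona-2,6-dienoate | CCOC(=O)/C=C(/CC)C[C@@H](CC)/C=C/CC | intermediate
13 | (2Z,5R,6E)-3,5-diethylnona-2,6-dien-1-ol | OC/C=C(/CC)C[C@@H](CC)/C=C/CC | intermediate
14 | {(2S,3R)-3-ethyl-3-[(2R,3E)-2-ethylhex-3-en-1-yl]oxiran-2-yl}methanol | OC[C@@H]1O[C@]1(CC)C[C@@H](CC)/C=C/CC | intermediate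
15 | (2R,3R)-2-(chloromethyl)-3-ethyl-3-[(2R,3E)-2-ethylhex-3-en-1-yl]oxirane | ClC[C@@H]1O[C@]1(CC)C[C@@H](CC)/C=C/CC | intermediate
16 | (3R,5R,6E)-3,5-diethylnon-6-en-1-yn-3-ol | C#C[C@@](O)(CC)C[C@@H](CC)/C=C/CC | intermediate
17 | (4S)-4-benzyl-3-butanoyl-1,3-oxazolidin-2-one | CCCC(=O)N1[C@@H](Cc2ccccc2)COC1=O | starting material
18 | 3-{[tert-butyl(dimethyl)silyl]oxy}propanal | O=CCCO[Si](C)(C)C(C)(C)C | starting material
19 | (4S)-4-benzyl-3-[(2S,3R)-5-{[tert-butyl(dimethyl)silyl]oxy}-2-ethyl-3-hydroxypentanoyl]-1,3-oxazolidin-2-one | CC[C@@H]([C@H](O)CCO[Si](C)(C)C(C)(C)C)C(=O)N1[C@@H](Cc2ccccc2)COC1=O | intermediate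
20 | (4S)-4-benzyl-3-[(2S,3R)-3,5-bis{[tert-butyl(dimethyl)silyl]oxy}-2-ethylpentanoyl]-1,3-oxazolidin-2-one | CC[C@@H]([C@H](O[Si](C)(C)C(C)(C)C)CCO[Si](C)(C)C(C)(C)C)C(=O)N1[C@@H](Cc2ccccc2)COC1=O | intermediate
21 | (2R,3R)-3,5-bis{[tert-butyl(dimethyl)silyl]oxy}-2-ethylpentan-1-ol | CC[C@@H]([C@H](O[Si](C)(C)C(C)(C)C)CCO[Si](C)(C)C(C)(C)C)CO | intermediate
22 | (3R,4S)-1,3-bis{[tert-butyl(dimethyl)silyl]oxy}-4-(iodomethyl)hexane | CC[C@@H]([C@H](O[Si](C)(C)C(C)(C)C)CCO[Si](C)(C)C(C)(C)C)CI | intermediate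
23 | (3E,5R,7R,11R,12R)-12,14-bis{[tert-butyl(dimethyl)silyl]oxy}-5,7,11-triethyltetradec-3-en-8-yn-7-ol | CC/C=C/[C@H](CC)C[C@](O)(CC)C#CC[C@@H](CC)[C@H](O[Si](C)(C)C(C)(C)C)CCO[Si](C)(C)C(C)(C)C | intermediate
24 | (3R,4R,8R,10R,11E)-4,8,10-triethyltetradec-11-en-6-yne-1,3,8-triol | CC/C=C/[C@H](CC)C[C@](O)(CC)C#CC[C@@H](CC)[C@H](O)CCO | intermediate
25 | (3R,4R,8R,10R,11E)-4,8,10-triethyl-3,8-dihydroxytetradec-11-en-6-yn-1-yl 4-methylbenzenesulfonate | CC/C=C/[C@H](CC)C[C@](O)(CC)C#CC[C@@H](CC)[C@H](O)CCOS(=O)(=O)c1ccc(C)cc1 | intermediate (not isolated)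
26 | (3E,5R,7R,11R)-5,7-diethyl-11-[(2R)-oxetan-2-yl]tridec-3-en-8-yn-7-ol | CC/C=C/[C@H](CC)C[C@](O)(CC)C#CC[C@@H](CC)[C@H]1CCO1 | intermediate
27 | (3E,5R,7R,11R)-5,7-diethyl-11-[(2R)-oxetan-2-yl]tridec-3-en-8-yn-7-yl methanesulfonate | CC/C=C/[C@H](CC)C[C@](OS(C)(=O)=O)(CC)C#CC[C@@H](CC)[C@H]1CCO1 | intermediate (not isolated)
28 | (2R)-2-[(3R,5M,9R,10E)-5,7,9-triethyltrideca-5,6,10-trien-3-yl]oxetane | CC/C=C/[C@H](CC)CC(CC)=[C@]=C(CC)C[C@@H](CC)[C@H]1CCO1 | intermediate
29 | (3S,4R,6M,10R,11E)-4,6,8,10-tetraethyl-3-hydroperoxytetradeca-6,7,11-trien-1-ol | CC/C=C/[C@H](CC)CC(CC)=[C@]=C(CC)C[C@@H](CC)[C@H](CCO)OO | intermediate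
30 | 2-[(3S,4R,6S)-6-[(1E,4R,5E)-2,4-diethylocta-1,5-dien-1-yl]-4,6-diethyl-1,2-dioxan-3-yl]ethan-1-ol | CC/C=C/[C@H](CC)C/C(=C/[C@]1(CC)C[C@@H](CC)[C@H](CCO)OO1)CC | intermediate
31 | 2-[(3S,4R,6S)-6-[(1E,4R,5E)-2,4-diethylocta-1,5-dien-1-yl]-4,6-diethyl-1,2-dioxan-3-yl]acetaldehyde | CC/C=C/[C@H](CC)C/C(=C/[C@]1(CC)C[C@@H](CC)[C@H](CC=O)OO1)CC | intermediate (not isolated)
32 | 2-[(3S,4R,6S)-6-[(1E,4R,5E)-2,4-diethylocta-1,5-dien-1-yl]-4,6-diethyl-1,2-dioxan-3-yl]acetic acid | CC/C=C/[C@H](CC)C/C(=C/[C@]1(CC)C[C@@H](CC)[C@H](CC(=O)O)OO1)CC | target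

Total step count: 21. Longest linear sequence: 17 (steps 1–10 and 15–21).

Steps most likely to fail

1. Step 20 (proposed new method). The gold catalyst may epimerise the allene axis before ring closure, the two chair-like modes of attack may be poorly separated (the other mode leads to the 6-epi,7Z isomer), or the hydroperoxide may decompose at the metal instead of adding. The fallback uses known chemistry, sets out from 26 and returns at 30; it gives up the axis and closes the ring through a tertiary allylic cation. A Meyer–Schuster rearrangement of 26 (Ph3PAuNTf2 cat., MeOH, toluene) would give, after separation from its 6Z isomer (which can be re-equilibrated with catalytic iodine), the enone (3R,6E,9R,10E)-7,9-diethyl-3-[(2R)-oxetan-2-yl]trideca-6,10-dien-5-one F1. EtMgBr with CeCl3 would add 1,2 to give the tertiary allylic alcohol (3R,5RS,6E,9R,10E)-5,7,9-triethyl-3-[(2R)-oxetan-2-yl]trideca-6,10-dien-5-ol F2, whose two C5 epimers converge later. Perhydrolysis of the oxetane as in step 19 would give (3S,4R,6RS,7E,10R,11E)-4,6,8,10-tetraethyl-3-hydroperoxytetradeca-7,11-diene-1,6-diol F3. Catalytic camphorsulfonic acid in CH2Cl2 at 0 °C would then ionise the tertiary allylic alcohol so that the C3 hydroperoxide closes the six-membered ring (acid-catalysed cyclodehydration of a hydroxy hydroperoxide), returning to 30 with C6 set only by the chair preference and the 6-epimer to be removed by chromatography.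

2. Step 19. Hydrogen peroxide may open the oxetane at the primary carbon or through a cation-like path with loss of inversion, and the peroxomolybdate may oxidise the electron-rich allene. The fallback sets out from 24 and returns at 29; it replaces strained-ring opening by sulfonate displacement. Silylation of the primary hydroxyl (TBSCl, imidazole) would give (3R,4R,8R,10R,11E)-1-{[tert-butyl(dimethyl)silyl]oxy}-4,8,10-triethyltetradec-11-en-6-yne-3,8-diol F4. Double mesylation (n-BuLi, MsCl, −78 °C) would give (3R,4R,8R,10R,11E)-1-{[tert-butyl(dimethyl)silyl]oxy}-4,8,10-triethyltetradec-11-en-6-yne-3,8-diyl dimethanesulfonate F5, used without isolation. The ethylcopper reagent of step 18 should attack only the propargylic mesylate and give the allene (3R,4R,6M,10R,11E)-1-{[tert-butyl(dimethyl)silyl]oxy}-4,6,8,10-tetraethyltetradeca-6,7,11-trien-3-yl methanesulfonate F6. SN2 displacement of the secondary mesylate by hydroperoxide anion (H2O2, KOH, MeOH/THF) with inversion would give tert-butyl{[(3S,4R,6M,10R,11E)-4,6,8,10-tetraethyl-3-hydroperoxytetradeca-6,7,11-trien-1-yl]oxy}dimethylsilane F7, and HF·pyridine would remove the silyl ether to reach 29.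

3. Step 18. Ionisation of the tertiary propargylic mesylate ahead of copper attack would erode the anti transfer to the axis, and hydride transfer from the ethylcopper reagent would give the reduced, trisubstituted allene. The fallback sets out from 26 and returns at 28; it replaces organocopper substitution by palladium cross-coupling. Acylation (n-BuLi, ClCO2Me) would give (3E,5R,7R,11R)-5,7-diethyl-11-[(2R)-oxetan-2-yl]tridec-3-en-8-yn-7-yl methyl carbonate F8. The zerovalent palladium complex Pd(PPh3)4 (cat.) with EtZnCl (from EtMgBr and ZnCl2) in THF should then give 28 by anti oxidative addition to an allenylpalladium, transmetalation and reductive elimination.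

Further compounds
F1 | step 20 | (3R,6E,9R,10E)-7,9-diethyl-3-[(2R)-oxetan-2-yl]trideca-6,10-dien-5-one | CC/C=C/[C@H](CC)C/C(CC)=C/C(=O)C[C@@H](CC)[C@H]1CCO1
F2 | step 20 | (3R,5RS,6E,9R,10E)-5,7,9-triethyl-3-[(2R)-oxetan-2-yl]trideca-6,10-dien-5-ol | CC/C=C/[C@H](CC)C/C(CC)=C/C(O)(CC)C[C@@H](CC)[C@H]1CCO1
F3 | step 20 | (3S,4R,6RS,7E,10R,11E)-4,6,8,10-tetraethyl-3-hydroperoxytetradeca-7,11-diene-1,6-diol | CC/C=C/[C@H](CC)C/C(CC)=C/C(O)(CC)C[C@@H](CC)[C@H](CCO)OO
F4 | step 19 | (3R,4R,8R,10R,11E)-1-{[tert-butyl(dimethyl)silyl]oxy}-4,8,10-triethyltetradec-11-en-6-yne-3,8-diol | CC/C=C/[C@H](CC)C[C@](O)(CC)C#CC[C@@H](CC)[C@H](O)CCO[Si](C)(C)C(C)(C)C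
F5 | step 19 | (3R,4R,8R,10R,11E)-1-{[tert-butyl(dimethyl)silyl]oxy}-4,8,10-triethyltetradec-11-en-6-yne-3,8-diyl dimethanesulfonate | CC/C=C/[C@H](CC)C[C@](OS(C)(=O)=O)(CC)C#CC[C@@H](CC)[C@H](OS(C)(=O)=O)CCO[Si](C)(C)C(C)(C)C
F6 | step 19 | (3R,4R,6M,10R,11E)-1-{[tert-butyl(dimethyl)silyl]oxy}-4,6,8,10-tetraethyltetradeca-6,7,11-trien-3-yl methanesulfonate | CC/C=C/[C@H](CC)CC(CC)=[C@]=C(CC)C[C@@H](CC)[C@H](OS(C)(=O)=O)CCO[Si](C)(C)C(C)(C)C
F7 | step 19 | tert-butyl{[(3S,4R,6M,10R,11E)-4,6,8,10-tetraethyl-3-hydroperoxytetradeca-6,7,11-trien-1-yl]oxy}dimethylsilane | CC/C=C/[C@H](CC)CC(CC)=[C@]=C(CC)C[C@@H](CC)[C@H](CCO[Si](C)(C)C(C)(C)C)OO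
F8 | step 18 | (3E,5R,7R,11R)-5,7-diethyl-11-[(2R)-oxetan-2-yl]tridec-3-en-8-yn-7-yl methyl carbonate | CC/C=C/[C@H](CC)C[C@](OC(=O)OC)(CC)C#CC[C@@H](CC)[C@H]1CCO1
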